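**Retrosynthetic overview**
- The target comes from a methyl ester/bis(methyl ether) hydroquinone by one Lewis-acid deprotection; the hydroquinone comes from para-hydroxylation (C3′–O) of a 6′-hydroxy-4′-methoxy salicylate.
- The plan rests on the benzoate ring C1′–C6′: CO2H on C1′, the chromonyl CH2 on C2′, oxygens on C4′ and C6′ (1,3 to each other, C6′–O ortho to the carboxyl). A 1,3-dioxygenated vinylketene acetal (C1→C6′, C2→C5′, C3→C4′, C4→C3′) delivers this pattern onto an alkynoate (Cα→C1′, Cβ→C2′).
- The salicylate is cut at C2′–C3′ and C1′–C6′ into the chromon-2-ylmethyl ynoate and 1,3-dimethoxy-1-(trimethylsilyloxy)butadiene (two steps from methyl acetoacetate).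
- The ynoate comes from methyl propiolate and a 2-(bromomethyl)chromone. The bromide is made by oxalate Claisen/cyclodehydration, ester reduction and Appel bromination, so no radical bromination is run next to the heptyl chain. The acetophenone comes from 1-bromo-3,5-dimethoxybenzene and heptylmagnesium bromide.
- Ring order: the carbocycle of the chromone is bought; the 4-pyranone ring closes in step 4; the benzoate ring in step 10.

Key step: step 10

Assumption: the target has no stereogenic element, so the achiral compound itself is the required single species and no stereocontrol is needed.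

**Step 1**
Reactants: 1 1-bromo-3,5-dimethoxybenzene; 2 heptylmagnesium bromide
Product: 3 1-heptyl-3,5-dimethoxybenzene
Conditions: NiCl2(dppp) (cat.), THF/Et2O, 0 °C → reflux
Reagents that add atoms: none
Why: Kumada–Corriu coupling of an aryl bromide with a primary alkyl Grignard reagent, in which the chelating diphosphine on nickel suppresses β-hydride elimination and no Grignard-sensitive group is present.

**Step 2**
Reactants: 3 1-heptyl-3,5-dimethoxybenzene; 4 acetyl chloride
Product: 5 1-(2-heptyl-4,6-dimethoxyphenyl)ethan-1-one
Conditions: AlCl3 (1.1 equiv), CH2Cl2, −10 → 0 °C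
Reagents that add atoms: none
Why: Friedel–Crafts acylation, expected at the position ortho to the alkyl chain (para to one methoxy, ortho to the other) rather than at the more hindered carbon between the two methoxy groups, as is usual for 5-alkylresorcinol dimethyl ethers.

**Step 3**
Reactants: 5 1-(2-heptyl-4,6-dimethoxyphenyl)ethan-1-one
Product: 6 1-(2-heptyl-6-hydroxy-4-methoxyphenyl)ethan-1-one
Conditions: BCl3 (1.2 equiv), CH2Cl2, −78 → 0 °C; aq. work-up
Reagents that add atoms: none
Why: Chelation-controlled mono-demethylation, in which boron bound to the ketone oxygen delivers chloride only to the ortho methoxy group and leaves the para methoxy group untouched.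

**Step 4**
Reactants: 6 1-(2-heptyl-6-hydroxy-4-methoxyphenyl)ethan-1-one; 7 diethyl oxalate
Product: 9 ethyl 5-heptyl-7-methoxy-4-oxo-4H-chromene-2-carboxylate, via diketo ester 8 (not isolated)
Conditions: NaOEt (3 equiv), EtOH, reflux; then conc. HCl (cat.), EtOH, reflux
Reagents that add atoms: none
Why: Claisen condensation of the methyl ketone with the non-enolisable oxalate followed by acid cyclodehydration of the o-hydroxyaryl diketo ester, the classical chromone-2-carboxylate synthesis.

**Step 5**
Reactants: 9 ethyl 5-heptyl-7-methoxy-4-oxo-4H-chromene-2-carboxylate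
Product: 10 5-heptyl-2-(hydroxymethyl)-7-methoxy-4H-chromen-4-one
Conditions: NaBH4, MeOH/THF, 0 °C
Reagents that add atoms: none
Why: Chemoselective borohydride reduction of the activated α-oxygenated acrylate-type ester, which at 0 °C is reduced faster than the deactivated vinylogous-ester carbonyl of the pyranone, as known for chromone-2-carboxylates.

**Step 6**
Reactants: 10 5-heptyl-2-(hydroxymethyl)-7-methoxy-4H-chromen-4-one
Product: 11 2-(bromomethyl)-5-heptyl-7-methoxy-4H-chromen-4-one
Conditions: CBr4, PPh3, CH2Cl2, 0 °C
Reagents that add atoms: carbon tetrabromide, BrC(Br)(Br)Br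
Why: Appel bromination of a primary allylic-type alcohol under neutral conditions, which puts the halogen only on the C2 carbon and avoids radical conditions that would also attack the benzylic CH2 of the heptyl chain and C3.

**Step 7**
Reactants: 11 2-(bromomethyl)-5-heptyl-7-methoxy-4H-chromen-4-one; 12 methyl propiolate
Product: 14 methyl 4-(5-heptyl-7-methoxy-4-oxo-4H-chromen-2-yl)but-2-ynoate, via iodide 13 (not isolated)
Conditions: CuI (1.0 equiv), NaI (1.0 equiv), K2CO3 (1.0 equiv), DMF, 0 °C → rt
Reagents that add atoms: none
Why: Copper(I)-acetylide alkylation after in situ Finkelstein exchange, the sp–sp3 coupling used to join methyl propiolate to propargylic and allylic halides, run with a mild carbonate base to limit isomerisation of the new doubly activated CH2.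

**Step 8**
Reactants: 15 methyl acetoacetate
Product: 16 methyl (E)-3-methoxybut-2-enoate
Conditions: HC(OMe)3, H2SO4 (cat.), MeOH, rt; distillation
Reagents that add atoms: trimethyl orthoformate, COC(OC)OC
Why: Acid-catalysed ketalisation and loss of methanol gives the conjugated enol ether, with the (E)-isomer expected as the thermodynamic product.

**Step 9**
Reactants: 16 methyl (E)-3-methoxybut-2-enoate
Product: 17 (E)-1,3-dimethoxy-1-(trimethylsilyloxy)buta-1,3-diene
Conditions: LDA, THF, −78 °C; TMSCl, −78 °C → rt; non-aqueous work-up, distillation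
Reagents that add atoms: chlorotrimethylsilane, C[Si](C)(C)Cl
Why: γ-Deprotonation of the vinylogous ester and O-silylation of the dienolate gives the vinylketene silyl methyl acetal (a known diene); its ketene-acetal geometry is drawn as (E) but either geometry should converge after aromatisation.

**Step 10**
Reactants: 14 methyl 4-(5-heptyl-7-methoxy-4-oxo-4H-chromen-2-yl)but-2-ynoate; 17 (E)-1,3-dimethoxy-1-(trimethylsilyloxy)buta-1,3-diene
Product: 20 methyl 2-[(5-heptyl-7-methoxy-4-oxo-4H-chromen-2-yl)methyl]-6-hydroxy-4-methoxybenzoate, via cycloadduct 18 (not isolated), via aryl silyl ether 19 (not isolated)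
Conditions: 17 (3 equiv), toluene, 100–110 °C, sealed tube; then 1 M HCl, THF, rt
Reagents that add atoms: none
Why: Thermal, polarised and asynchronous [4+2] cycloaddition in which the nucleophilic CH2 terminus (C4) of 17 bonds to the ester β-carbon of 14 (C2′–C3′) and the acetal carbon (C1) to the α-carbon (C1′–C6′), giving 1,4-cyclohexadiene 18; its silyl methyl ketal expels methanol to give aryl silyl ether 19, which dilute acid cleaves to the phenol. The closest known reaction type is the Diels–Alder benzannulation of 1-alkoxy-1-silyloxybuta-1,3-dienes with alkynoates and allenoates to give resorcylate and homophthalate esters. The benzoate ring is the only ring closed, by an intermolecular [4+2] that makes two σ-bonds followed by 1,4-elimination and aromatisation, and no stereocentre survives because the ketal carbon of 18 becomes aromatic. The regiochemistry needed (ester ortho to the new hydroxyl, chromonyl CH2 meta to the methoxy group) follows from pairing the most nucleophilic diene terminus with the Michael-acceptor carbon of the ynoate, and the ynoate should react in preference to the chromone C2=C3 bond because that alkene is a β-oxygenated, electron-rich enone and a poor dienophile. Should the doubly activated CH2 of 14 let it tautomerise to the allenoate, cycloaddition at the ester-conjugated allene bond, loss of methanol and inward shift of the exocyclic double bond would lead to the same arene 20.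

**Step 11**
Reactants: 20 methyl 2-[(5-heptyl-7-methoxy-4-oxo-4H-chromen-2-yl)methyl]-6-hydroxy-4-methoxybenzoate
Product: 22 methyl 2-[(5-heptyl-7-methoxy-4-oxo-4H-chromen-2-yl)methyl]-3,6-dihydroxy-4-methoxybenzoate, via aryl sulfate 21 (not isolated)
Conditions: K2S2O8 (1.1 equiv), aq. KOH, pyridine, 0 °C → rt; then HCl, Na2SO3, 70 °C
Reagents that add atoms: potassium peroxodisulfate, [K+].[K+].[O-]S(=O)(=O)OOS(=O)(=O)[O-]
Why: Elbs persulfate oxidation, in which the phenoxide of the only free phenol attacks the peroxide oxygen through its para carbon C3′ (as chelated o-hydroxyaryl carbonyl compounds are known to do) and warm acid hydrolyses the aryl sulfate to the hydroquinone while reclosing any pyranone opened by the cold alkali.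

**Step 12**
Reactants: 22 methyl 2-[(5-heptyl-7-methoxy-4-oxo-4H-chromen-2-yl)methyl]-3,6-dihydroxy-4-methoxybenzoate
Product: 23 2-[(5-heptyl-7-hydroxy-4-oxo-4H-chromen-2-yl)methyl]-3,4,6-trihydroxybenzoic acid
Conditions: BBr3 (10 equiv), CH2Cl2, −78 °C → rt, Ar; then H2O, 0 °C (degassed work-up)
Reagents that add atoms: none
Why: Boron tribromide dealkylation cleaves both aryl methyl ethers and, by bromide attack on the O-methyl carbon of the boron-chelated salicylate, the hindered methyl ester, so the air-sensitive and decarboxylation-prone trihydroxybenzoic acid never meets base or hot aqueous acid.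

**Compound list**
1 | 1-bromo-3,5-dimethoxybenzene | COc1cc(Br)cc(OC)c1 | starting material
2 | heptylmagnesium bromide | CCCCCCC[Mg]Br | starting material
3 | 1-heptyl-3,5-dimethoxybenzene | CCCCCCCc1cc(OC)cc(OC)c1 | intermediate
4 | acetyl chloride | CC(=O)Cl | starting material
5 | 1-(2-heptyl-4,6-dimethoxyphenyl)ethan-1-one | CCCCCCCc1cc(OC)cc(OC)c1C(C)=O | intermediate
6 | 1-(2-heptyl-6-hydroxy-4-methoxyphenyl)ethan-1-one | CCCCCCCc1cc(OC)cc(O)c1C(C)=O | intermediate
7 | diethyl oxalate | CCOC(=O)C(=O)OCC | starting material
8 | ethyl 4-(2-heptyl-6-hydroxy-4-methoxyphenyl)-2,4-dioxobutanoate (diketo ester, not isolated) | CCCCCCCc1cc(OC)cc(O)c1C(=O)CC(=O)C(=O)OCC | intermediate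
9 | ethyl 5-heptyl-7-methoxy-4-oxo-4H-chromene-2-carboxylate | CCCCCCCc1cc(OC)cc2oc(C(=O)OCC)cc(=O)c12 | intermediate
10 | 5-heptyl-2-(hydroxymethyl)-7-methoxy-4H-chromen-4-one | CCCCCCCc1cc(OC)cc2oc(CO)cc(=O)c12 | intermediate
11 | 2-(bromomethyl)-5-heptyl-7-methoxy-4H-chromen-4-one | CCCCCCCc1cc(OC)cc2oc(CBr)cc(=O)c12 | intermediate
12 | methyl propiolate | C#CC(=O)OC | starting material
13 | 5-heptyl-2-(iodomethyl)-7-methoxy-4H-chromen-4-one (iodide, not isolated) | CCCCCCCc1cc(OC)cc2oc(CI)cc(=O)c12 | intermediate
14 | methyl 4-(5-heptyl-7-methoxy-4-oxo-4H-chromen-2-yl)but-2-ynoate | CCCCCCCc1cc(OC)cc2oc(CC#CC(=O)OC)cc(=O)c12 | intermediate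
15 | methyl acetoacetate | COC(=O)CC(C)=O | starting material
16 | methyl (E)-3-methoxybut-2-enoate | CO/C(C)=C/C(=O)OC | intermediate
17 | (E)-1,3-dimethoxy-1-(trimethylsilyloxy)buta-1,3-diene | C=C(OC)/C=C(\OC)O[Si](C)(C)C | intermediate
18 | methyl 2-[(5-heptyl-7-methoxy-4-oxo-4H-chromen-2-yl)methyl]-4,6-dimethoxy-6-(trimethylsilyloxy)cyclohexa-1,4-diene-1-carboxylate (cycloadduct, racemic at the ketal carbon, not isolated) | CCCCCCCc1cc(OC)cc2oc(CC3=C(C(=O)OC)C(OC)(O[Si](C)(C)C)C=C(OC)C3)cc(=O)c12 | intermediate
19 | methyl 2-[(5-heptyl-7-methoxy-4-oxo-4H-chromen-2-yl)methyl]-4-methoxy-6-(trimethylsilyloxy)benzoate (aryl silyl ether, not isolated) | CCCCCCCc1cc(OC)cc2oc(Cc3cc(OC)cc(O[Si](C)(C)C)c3C(=O)OC)cc(=O)c12 | intermediate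
20 | methyl 2-[(5-heptyl-7-methoxy-4-oxo-4H-chromen-2-yl)methyl]-6-hydroxy-4-methoxybenzoate | CCCCCCCc1cc(OC)cc2oc(Cc3cc(OC)cc(O)c3C(=O)OC)cc(=O)c12 | intermediate
21 | potassium 3-hydroxy-2-(methoxycarbonyl)-6-methoxy-... aryl sulfate: methyl 2-[(5-heptyl-7-methoxy-4-oxo-4H-chromen-2-yl)methyl]-6-hydroxy-4-methoxy-3-(sulfonatooxy)benzoate, potassium salt (not isolated) | CCCCCCCc1cc(OC)cc2oc(Cc3c(OS(=O)(=O)[O-])c(OC)cc(O)c3C(=O)OC)cc(=O)c12.[K+] | intermediate
22 | methyl 2-[(5-heptyl-7-methoxy-4-oxo-4H-chromen-2-yl)methyl]-3,6-dihydroxy-4-methoxybenzoate | CCCCCCCc1cc(OC)cc2oc(Cc3c(O)c(OC)cc(O)c3C(=O)OC)cc(=O)c12 | intermediate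
23 | 2-[(5-heptyl-7-hydroxy-4-oxo-4H-chromen-2-yl)methyl]-3,4,6-trihydroxybenzoic acid | CCCCCCCc1cc(O)cc2oc(Cc3c(O)c(O)cc(O)c3C(=O)O)cc(=O)c12 | target

**Step count**
Total: 12 steps. Longest linear sequence: 10 steps (steps 1–7 and 10–12); the diene branch (steps 8–9) joins at step 10.

**Steps most likely to fail**

1. Step 10 (key step). The cycloaddition of the β-alkyl-substituted ynoate may be slower than thermal desilylation or decomposition of the ketene acetal, and the ynoate may isomerise and oligomerise before it is trapped.
Fallback: it sets out from diene 17 and acetophenone 6 and comes back at 20. Diene 17 would be combined with commercial dimethyl penta-2,3-dienedioate (COC(=O)C=C=CC(=O)OC; toluene, 0 °C → rt, then dilute HCl). This is the established cycloaddition–aromatisation route to homophthalates and should give methyl 2-hydroxy-4-methoxy-6-(2-methoxy-2-oxoethyl)benzoate F1. Claisen condensation of the sodium enolate of 6 with the aliphatic ester of F1 (NaH in excess, THF, reflux) would give methyl 2-[4-(2-heptyl-6-hydroxy-4-methoxyphenyl)-2,4-dioxobutyl]-6-hydroxy-4-methoxybenzoate F2; the doubly ortho-substituted, phenoxide-deactivated aryl ester should not compete. Acid cyclodehydration (HCl, MeOH, reflux) would then close the pyranone ring to give 20. The chromone is thus built last and the sensitive ynoate is avoided.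

2. Step 11. The persulfate oxidation may stop at low conversion, the hydroquinone formed may be oxidised further, the acidic CH2 between the two rings may be oxidised, and the alkali may partly saponify the ester.
Fallback: it sets out from 20 and comes back at 22. Oxidative dearomatisation of the phenol with PhI(OCOCF3)2 (2.2 equiv, MeCN/H2O, 0 °C) should place water at the free para carbon and give methyl 2-[(5-heptyl-7-methoxy-4-oxo-4H-chromen-2-yl)methyl]-4-methoxy-3,6-dioxocyclohexa-1,4-diene-1-carboxylate F3. Immediate reduction with aqueous Na2S2O4 (EtOAc/H2O, rt) would give hydroquinone 22 without any alkaline stage.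

3. Step 7. The carbonate base may isomerise the product to the allenoate or alkylate its doubly activated CH2 a second time, and iodide or carbonate may add to the electron-poor alkyne.
Fallback: it sets out from 12 and 11 and comes back at 14. Methyl propiolate 12 would be deprotonated and stannylated (LDA, THF, −78 °C; Bu3SnCl) to give methyl 3-(tributylstannyl)prop-2-ynoate F4. A base-free Stille coupling of F4 with bromide 11 (Pd2(dba)3, tri(2-furyl)phosphine, THF, 50 °C) would give 14 under neutral conditions.

**Further compounds**
F1 | step 10 | methyl 2-hydroxy-4-methoxy-6-(2-methoxy-2-oxoethyl)benzoate | COC(=O)Cc1cc(OC)cc(O)c1C(=O)OC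
F2 | step 10 | methyl 2-[4-(2-heptyl-6-hydroxy-4-methoxyphenyl)-2,4-dioxobutyl]-6-hydroxy-4-methoxybenzoate | CCCCCCCc1cc(OC)cc(O)c1C(=O)CC(=O)Cc1cc(OC)cc(O)c1C(=O)OC
F3 | step 11 | methyl 2-[(5-heptyl-7-methoxy-4-oxo-4H-chromen-2-yl)methyl]-4-methoxy-3,6-dioxocyclohexa-1,4-diene-1-carboxylate | CCCCCCCc1cc(OC)cc2oc(CC3=C(C(=O)OC)C(=O)C=C(OC)C3=O)cc(=O)c12
F4 | step 7 | methyl 3-(tributylstannyl)prop-2-ynoate | CCCC[Sn](CCCC)(CCCC)C#CC(=O)OC
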